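(The numbers in the tables are simulated for substances that don't exist, and the scatter is random.)

North's readings cannot tell a straight line from a slow exponential: with a scatter of 1 percentage point, either curve passes through them.

| setting | north | flask |
|---|---|---|
| J | 1.1 M | 1.1 M |
| X | 200 mM (held) | 200 mM (held) |
| G | 0.083 M | 0.0550 M |
| remark | run made earlier |  |
| time |  | 2.5 h |

north run (percent of the J charged)

| time / min | E / % | J / % |
|---|---|---|
| 4.00 | 0.9 | 100.6 |
| 8.00 | 1.3 | 98.3 |
| 20.0 | 5.0 | 94.5 |
| 50.0 | 14.9 | 83.6 |

(standard deviation of a reading: 1 percentage point)

- at the start none of D is dissolved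
- reactions considered so far: X <-> D; J + D -> E; D <-> Z; D + G -> Q
- no earlier run changes the charge of G; that part of a forecast is a guess

1. how much E there is at 2.5 h, in percent of the J charged
2. the change that raises the amount of E at 2.5 h, in percent of the J charged most ("none" if none brings more than 2 percentage points) (alpha / gamma / none)
3. amount of E at 2.5 h, in percent of the J charged, after alpha

- alpha: doubling the saturation concentration of X, all else as stated
- gamma: doubling the transfer coefficient of X, all else as stated

Two chemists read this run differently. The first says D is fed at a steady rate, so E climbs in a straight line. Her last two readings give a slope of 0.00330 /min of the J charged. The line meets zero at 4.85 min, and at 2.5 h it stands at 47.9%.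

The second says D sits at a steady level, so J decays exponentially. Between the same two readings the logarithm of the unreacted fraction falls at 0.00367 /min: this is the clock constant of J, a pseudo-first-order constant. Run on from 20.0 min, it gives 41.0%, which is less than the line by 6.9 points.

G is the smaller charge, 5.00% of J's. Its effect on the flask is a guess. If the lag is the whole of that effect, it is worth 1.6 points of E, less than the gap. So G does not end the dispute. I commit to the clock's 41.0%.

The forecast takes the clock's side but adds to it: 45%, best alpha, then 70%. In its words, “I therefore nudge the estimate to about 45%”.

    X ⇌ D, rate k1*(csat - [D]) (kL = 0.00505 /s)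
    J + D → E (k = 3.54 × 10⁻⁴ /M/s)
    D ⇌ Z (K = 90.0, k = 3.82 × 10⁻⁴ /s)
    D + G → Q (k = 0.0171 /M/s)

The flask gives 42.2%, and 67.1% after alpha, which adds 25 points against 2.4 points for gamma. At 1.25 h the line reads 23.1% against the flask's 23.3%. In the flask, G fell to 13.0% of its charge by 0.250 h, when D already stood at 0.167 M, and to 0% by 1.25 h. D then held between 0.176 M and 0.179 M while J fell to 57.8%. For the same flask left until 10 h, the clock gives 88.7% and the line 196%; that flask holds 90.0%.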